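The numbers in the tables are calculated on assumed constants, and the scatter is random.

Read the J column of the red run first: north repeats its charge, and the set-ups asked about hold the same J, L and Z.

| setting | red | teal | ochre | south-east | north | south | west |
|---|---|---|---|---|---|---|---|
| J | 0.050 M | 0.070 M | 0.11 M | 0.050 M | 0.050 M | 0.050 M (fed, over 3.00 d) | 0.050 M |
| L | 1.05 equiv | 1.05 equiv | 1.05 equiv | 1.05 equiv | 1.05 equiv | 1.05 equiv | 1.05 equiv |
| Z | 2.6 mol% | 2.6 mol% | 2.6 mol% | 2.6 mol% | 2.6 mol% | 2.6 mol% | 2.6 mol% |
| remark | run made earlier | run made earlier | run made earlier | one stirred flow tank at steady state, fed with the mixture as stated, mean residence time 15.0 d | everything together in a closed stirred flask, run for 3.0 d | all but J at the start; J goes in evenly over 3.00 d, the run ends at 3.0 d | one stirred flow tank at steady state, fed with the mixture as stated, mean residence time 3.0 d |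
| time |  |  |  |  | 3.0 d | 3.0 d |  |

| run | time / d | X / % | Q / % | J / % |
|---|---|---|---|---|
| red | 0.250 | 5.0 | 0.2 | 95.4 |
| red | 0.500 | 9.3 | 0.2 | 89.9 |
| red | 1.25 | 21.5 | 0.9 | 77.9 |
| red | 3.00 | 39.0 | 2.9 | 57.0 |
| teal | 0.333 | 8.2 | 0.1 | 90.7 |
| teal | 0.833 | 19.5 | 0.9 | 79.8 |
| teal | 1.67 | 31.0 | 2.7 | 64.7 |
| teal | 2.50 | 40.3 | 4.7 | 54.0 |
| ochre | 0.333 | 12.7 | 0.9 | 86.4 |
| ochre | 0.833 | 25.0 | 2.4 | 72.0 |
| ochre | 1.67 | 37.4 | 6.3 | 54.6 |
| ochre | 2.50 | 45.0 | 8.8 | 42.8 |

(scatter of a reading: 0.3 percentage points)

- the stated concentrations are those of everything mixed, before any reaction; amounts are the same in each set-up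
- the earlier runs were read with a standard deviation of 0.3 percentage points
- steps thought possible: Z + X <-> E; L + E <-> Z + Q; J -> D; Q + Z <-> G + Z; J + Z -> Z + X
- the feed brings no volume worth counting
- the earlier runs were made in a closed, stirred flask

- the set-up with the highest amount of X at the outlet or at the end, in percent of the J put in ("none" if the first two lie within 2 percentage points) (south-east / north / south / west / none)
- amount of X at the outlet or at the end, in percent of the J put in, south-east
- amount of X at the outlet or at the end, in percent of the J put in, north
- amount of X at the outlet or at the end, in percent of the J put in, south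
- amount of X at the outlet or at the end, in percent of the J put in, west

1. First instants of red: J becomes X with Z present. At 0.500 d, J reads 89.9%, X 9.3% and Q 0.2%, against a scatter of 0.3 percentage points, so the drain of X to Q is barely readable. The loss of J reads 0.213 d⁻¹ here.

2. Middle of red: between 1.25 d and 3.00 d the same reckoning gives 0.178 d⁻¹, lower than at the start, so J loss slows as X builds. Meanwhile the gain of Q reads 11.4% of the gain of X in red, more than the 2.15% read for the first stage, a first-stage figure resting on a Q reading of the size of the scatter, so in these readings the drain gains on the formation of X.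

3. End of red: over the whole run, the natural logarithm of J charged over J left, divided by the time, gives the run-average J-loss constant, a pseudo-first-order constant for this charge: 0.187 d⁻¹.

4. Tanks: for a first-order loss at steady state, the share of J left is one over one plus the constant times the residence time. This reckoning puts J at 64.0% in west and 26.2% in south-east. The constant read in red is lower late than early and a tank stands at its late composition, so the south-east J is expected somewhat above that figure.

5. Forecast: X of 46.5% (42% to 51%) in south-east, 39.2% north, 23% south and 30.5% west, with south-east best. It takes about 71 percent of J converted in south-east, where this reckoning takes 73.8%, and says of that tank: “This extrapolates furthest, so it is the least certain”.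

The flasks give X of 54.3% in south-east, 38.9% north, 22.7% south and 30.6% west, so south-east comes first, and the forecast's south-east figure lies 7.8 points low.

    Z + X ⇌ E (K = 13.2 M⁻¹, k = 29.7 M⁻¹ h⁻¹)
    L + E ⇌ Z + Q (K = 0.360, k = 3.67 M⁻¹ h⁻¹)
    J → D (k = 7.43 × 10⁻⁵ h⁻¹)
    Q + Z ⇌ G + Z, rate k4*[Z]*[Q] forward; the back reaction follows from the equilibrium constant (K = 3.09, k = 4.29 M⁻¹ h⁻¹)
    J + Z → Z + X (k = 6.75 M⁻¹ h⁻¹)

J stood at 65.1% in west against the reckoned 64.0%, and at 29.7% in south-east against 26.2%, so the south-east constant comes to 0.158 d⁻¹, below 0.187 d⁻¹. The forecast's converted J of about 71 percent in south-east stands near the flask's 70.3%, and the two part on the drain, where the forecast counted about 23 percent as Q loss. With J at 0.0148 M and L at 0.0452 M in the south-east tank, X had passed on to 7.25% of Q and 7.28% of G, together 14.5%.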